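**Plan**
- Numbering: the heptane chain runs from C1 (CH2 on the 4‑hydroxy‑3‑methoxyphenyl ring) to C7 (CH2 on the catechol ring). C3 and C5 carry the acetates, (3R,5S), a syn pair.
- Enabling feature: C1 is a benzylic CH2 placed 1,5 to the oxygen on C5. The chain can therefore be read as an opened oxane (ring O plus C1–C5) whose benzylic C1–O bond was hydrogenolysed, with C3 as the 4‑position of that ring.
- Retrosynthetic cuts, in order: phenol/acetate adjustment; C1–H back to C1–O (oxane); C3 carbinol back to C3 ketone; C1–C2, C1–O and C3=O by an alkyne Prins reaction into vanillin acetate (C1) and a C2–C7 homopropargylic alcohol; C4–C5 by propargylation of a 3‑arylpropanal.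
- Forward: C4–C5 is joined first, then C1–C2/C1–O closes the only, temporary, ring. C3 is reduced on the ring, one hydrogenolysis opens the ring and removes the benzyl groups, and peracetylation followed by selective aryl‑acetate removal finishes.
- Stereochemistry: C5 comes from chiral phosphoric acid catalysis. C3 is relayed from C5 through the 2,6‑cis chair by equatorial hydride delivery. C1 is a transient centre.

Key step: step 4

Assumption: the (R)-configured phosphoric acid is taken to direct the allenylboronate to the Re face of the unbranched aldehyde 4, as this catalyst class does with other aldehydes; if the sense were opposite, the (S)-catalyst would be used. Compounds 1, 5 and 8 are catalogue chemicals.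

**Step 1**
Reactants: 1 3-(3,4-dihydroxyphenyl)propanoic acid
Product: 2 benzyl 3-[3,4-bis(benzyloxy)phenyl]propanoate
Conditions: BnBr (3.6 equiv), K2CO3 (4 equiv), DMF, 60 °C
Reagents that add atoms: benzyl bromide, BrCc1ccccc1
Why: Williamson etherification and carboxylate O‑alkylation (SN2) should benzylate both phenols and the acid in one operation, the benzyl ester then serving as the handle for the reduction.

**Step 2**
Reactants: 2 benzyl 3-[3,4-bis(benzyloxy)phenyl]propanoate
Product: 4 3-[3,4-bis(benzyloxy)phenyl]propanal, via aluminium hemiacetal 3 (not isolated)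
Conditions: i-Bu2AlH (1.1 equiv), CH2Cl2, −78 °C; MeOH, then aq. KNaC4H4O6
Reagents that add atoms: none
Why: Partial ester reduction with i-Bu2AlH: one hydride adds at −78 °C to give the tetrahedral aluminium hemiacetal 3, which is stable at that temperature and should release the aldehyde and benzyl alcohol only on hydrolytic work‑up, the aryl benzyl ethers being inert.

**Step 3**
Reactants: 4 3-[3,4-bis(benzyloxy)phenyl]propanal; 5 allenylboronic acid pinacol ester (4,4,5,5-tetramethyl-2-(propa-1,2-dienyl)-1,3,2-dioxaborolane)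
Product: 7 (S)-1-[3,4-bis(benzyloxy)phenyl]hex-5-yn-3-ol, via pinacol borate ester 6 (not isolated)
Conditions: 5 (1.5 equiv), (R)-3,3'-bis(2,4,6-triisopropylphenyl)-1,1'-binaphthyl-2,2'-diyl hydrogen phosphate (10 mol %), 4 Å MS, toluene, −20 °C; aq. NaHCO3
Reagents that add atoms: none
Why: Chiral phosphoric acid‑catalysed propargylboration of an aldehyde (SE2' transfer from the allenylboronate through a closed six‑membered transition state): the acid binds a boronate oxygen and the formyl hydrogen and should direct C–C bond formation to the Re face, setting the (S)-carbinol that becomes C5, and borate 6 is hydrolysed on work‑up.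

**Step 4**
Reactants: 7 (S)-1-[3,4-bis(benzyloxy)phenyl]hex-5-yn-3-ol; 8 4-formyl-2-methoxyphenyl acetate (vanillin acetate)
Product: 10 4-[(2S,6S)-6-{2-[3,4-bis(benzyloxy)phenyl]ethyl}-4-oxooxan-2-yl]-2-methoxyphenyl acetate (2,6-cis oxan-4-one), via cyclic enol 9 (not isolated)
Conditions: 8 (1.2 equiv), CF3SO3H (1.2 equiv), H2O (2 equiv), CH2Cl2, −20 to 0 °C; aq. NaHCO3
Reagents that add atoms: water, O
Why: Alkyne Prins cyclisation: acid‑mediated condensation of the C5 hydroxyl of 7 with aldehyde 8 gives, through the hemiacetal, an (E)-oxocarbenium ion whose carbon (C1) is attacked by the terminal alkyne carbon (C2), and the developing cyclic vinyl cation is captured at C3 by water to give enol 9, which tautomerises to ketone 10. The closest known reactions are the halo‑ and hydrative alkyne Prins cyclisations of secondary homopropargylic alcohols with aldehydes, which deliver 2,6‑cis 4‑halodihydropyrans or oxan‑4‑ones. The one ring formed (O, C1–C5) closes in the 6‑endo‑dig mode. The new stereocentre C1 is controlled by the C5 centre through a chair‑like transition state in which the aryl group and the arylethyl chain are both equatorial, hence 2,6‑cis; C1 is erased later, but this chair is what step 5 relies on. The step must leave C5 untouched and must end in oxygen capture: the acetoxy group keeps the arene electron‑poor, which disfavours 2‑oxonia‑Cope exchange and benzylic ionisation, and the added water is meant to outcompete triflate at the vinyl cation. Low temperature and a short reaction time should also limit acid‑induced retro‑oxa‑Michael opening of the β‑alkoxy ketone and loss of benzyl ethers.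

**Step 5**
Reactants: 10 4-[(2S,6S)-6-{2-[3,4-bis(benzyloxy)phenyl]ethyl}-4-oxooxan-2-yl]-2-methoxyphenyl acetate
Product: 11 4-[(2S,4S,6S)-6-{2-[3,4-bis(benzyloxy)phenyl]ethyl}-4-hydroxyoxan-2-yl]-2-methoxyphenyl acetate (hydroxyl axial and trans to both ring substituents)
Conditions: LiBH(s-Bu)3 (1.2 equiv), THF, −78 °C; AcOH quench
Reagents that add atoms: none
Why: Diastereoselective ketone reduction with a bulky trialkylborohydride: in the chair with both substituents equatorial the axial hydrogens at C1 and C5 block the axial trajectory, so hydride should enter equatorially and give the axial C3 alcohol, which is syn to the C5 oxygen in the open chain, while the low temperature and the acidic, non‑oxidative quench should spare the aryl acetate.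

**Step 6**
Reactants: 11 4-[(2S,4S,6S)-6-{2-[3,4-bis(benzyloxy)phenyl]ethyl}-4-hydroxyoxan-2-yl]-2-methoxyphenyl acetate
Product: 13 4-[(3R,5S)-7-(3,4-dihydroxyphenyl)-3,5-dihydroxyheptyl]-2-methoxyphenyl acetate, via catechol oxanol 12 (not isolated)
Conditions: H2 (3 bar), Pd(OH)2/C, EtOAc–AcOH (3:1), rt
Reagents that add atoms: none
Why: Palladium‑catalysed hydrogenolysis of benzylic C–O bonds: the two aryl benzyl ethers should go first (12), followed by the cyclic secondary benzylic ether bond C1–O, a cleavage known from the reductive opening of 2‑aryl oxolane lignans and assisted here by acetic acid; the C3–O and C5–O bonds are not benzylic, so C1 becomes CH2 and the syn‑3,5‑diol is released with its two centres unchanged.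

**Step 7**
Reactants: 13 4-[(3R,5S)-7-(3,4-dihydroxyphenyl)-3,5-dihydroxyheptyl]-2-methoxyphenyl acetate
Product: 14 (3R,5S)-1-(4-acetoxy-3-methoxyphenyl)-7-(3,4-diacetoxyphenyl)heptane-3,5-diyl diacetate
Conditions: Ac2O (excess), pyridine, DMAP (cat.), CH2Cl2, 0 °C to rt
Reagents that add atoms: acetic anhydride, CC(=O)OC(C)=O
Why: DMAP‑catalysed acylation should esterify the two secondary alcohols and the two catechol hydroxyls exhaustively without affecting C3 or C5.

**Step 8**
Reactants: 14 (3R,5S)-1-(4-acetoxy-3-methoxyphenyl)-7-(3,4-diacetoxyphenyl)heptane-3,5-diyl diacetate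
Product: 15 (3R,5S)-7-(3,4-dihydroxyphenyl)-1-(4-hydroxy-3-methoxyphenyl)heptane-3,5-diyl diacetate (CNP0315129.1)
Conditions: NH4OAc, MeOH–H2O (4:1), rt, argon
Reagents that add atoms: none
Why: Chemoselective transesterification: aryl acetates are much better acyl donors than secondary alkyl acetates (phenoxide leaving group), so neutral NH4OAc in aqueous methanol should remove the three phenolic acetyl groups and keep the 3,5‑diacetate, the neutral medium also protecting the oxidation‑prone catechol.

**Compound list**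
1 | 3-(3,4-dihydroxyphenyl)propanoic acid | O=C(O)CCc1ccc(O)c(O)c1 | starting material
2 | benzyl 3-[3,4-bis(benzyloxy)phenyl]propanoate | O=C(OCc1ccccc1)CCc1ccc(OCc2ccccc2)c(OCc2ccccc2)c1 | intermediate
3 | [1-(benzyloxy)-3-[3,4-bis(benzyloxy)phenyl]propoxy]bis(2-methylpropyl)aluminium (aluminium hemiacetal, racemic at the hemiacetal carbon) | CC(C)C[Al](CC(C)C)OC(OCc1ccccc1)CCc1ccc(OCc2ccccc2)c(OCc2ccccc2)c1 | intermediate (not isolated)
4 | 3-[3,4-bis(benzyloxy)phenyl]propanal | O=CCCc1ccc(OCc2ccccc2)c(OCc2ccccc2)c1 | intermediate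
5 | allenylboronic acid pinacol ester | C=C=CB1OC(C)(C)C(C)(C)O1 | starting material
6 | 2-{[(3S)-1-[3,4-bis(benzyloxy)phenyl]hex-5-yn-3-yl]oxy}-4,4,5,5-tetramethyl-1,3,2-dioxaborolane | C#CC[C@@H](OB1OC(C)(C)C(C)(C)O1)CCc1ccc(OCc2ccccc2)c(OCc2ccccc2)c1 | intermediate (not isolated)
7 | (S)-1-[3,4-bis(benzyloxy)phenyl]hex-5-yn-3-ol | C#CC[C@@H](O)CCc1ccc(OCc2ccccc2)c(OCc2ccccc2)c1 | intermediate
8 | 4-formyl-2-methoxyphenyl acetate (vanillin acetate) | CC(=O)Oc1ccc(C=O)cc1OC | starting material
9 | 4-[(2S,6S)-6-{2-[3,4-bis(benzyloxy)phenyl]ethyl}-4-hydroxy-5,6-dihydro-2H-pyran-2-yl]-2-methoxyphenyl acetate (cyclic enol) | COc1cc([C@@H]2C=C(O)C[C@H](CCc3ccc(OCc4ccccc4)c(OCc4ccccc4)c3)O2)ccc1OC(C)=O | intermediate (not isolated)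
10 | 4-[(2S,6S)-6-{2-[3,4-bis(benzyloxy)phenyl]ethyl}-4-oxooxan-2-yl]-2-methoxyphenyl acetate | COc1cc([C@@H]2CC(=O)C[C@H](CCc3ccc(OCc4ccccc4)c(OCc4ccccc4)c3)O2)ccc1OC(C)=O | intermediate
11 | 4-[(2S,4S,6S)-6-{2-[3,4-bis(benzyloxy)phenyl]ethyl}-4-hydroxyoxan-2-yl]-2-methoxyphenyl acetate | COc1cc([C@@H]2C[C@@H](O)C[C@H](CCc3ccc(OCc4ccccc4)c(OCc4ccccc4)c3)O2)ccc1OC(C)=O | intermediate
12 | 4-[(2S,4S,6S)-6-[2-(3,4-dihydroxyphenyl)ethyl]-4-hydroxyoxan-2-yl]-2-methoxyphenyl acetate | COc1cc([C@@H]2C[C@@H](O)C[C@H](CCc3ccc(O)c(O)c3)O2)ccc1OC(C)=O | intermediate (not isolated)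
13 | 4-[(3R,5S)-7-(3,4-dihydroxyphenyl)-3,5-dihydroxyheptyl]-2-methoxyphenyl acetate | COc1cc(CC[C@H](C[C@H](CCc2ccc(O)c(O)c2)O)O)ccc1OC(C)=O | intermediate
14 | (3R,5S)-1-(4-acetoxy-3-methoxyphenyl)-7-(3,4-diacetoxyphenyl)heptane-3,5-diyl diacetate | COc1cc(CC[C@H](C[C@H](CCc2ccc(OC(C)=O)c(OC(C)=O)c2)OC(C)=O)OC(C)=O)ccc1OC(C)=O | intermediate
15 | (3R,5S)-7-(3,4-dihydroxyphenyl)-1-(4-hydroxy-3-methoxyphenyl)heptane-3,5-diyl diacetate | COc1cc(CC[C@H](C[C@H](CCc2ccc(O)c(O)c2)OC(C)=O)OC(C)=O)ccc1O | target

**Step count and weak points**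
Total: 8 steps. Longest linear sequence: 8 steps (from 1; compounds 5 and 8 are purchased).

Step 4. The vinyl cation may be captured by triflate instead of water, the alkyne may add too slowly to the aryl‑stabilised oxocarbenium ion, or the acid may strip a benzyl ether. The fallback sets out from 7 and uses the alkene Prins reaction. Semihydrogenation of 7 (H2, Pd/CaCO3 poisoned with Pb(OAc)2, quinoline, EtOAc) would give (S)-1-[3,4-bis(benzyloxy)phenyl]hex-5-en-3-ol F1. Cyclisation of F1 with aldehyde 8 in CF3CO2H–CH2Cl2 at 0 °C should give the all‑cis 4-[(2S,4R,6S)-6-{2-[3,4-bis(benzyloxy)phenyl]ethyl}-4-(trifluoroacetoxy)oxan-2-yl]-2-methoxyphenyl acetate F2. Brief treatment with aqueous NaHCO3 in THF would hydrolyse it to the equatorial alcohol 4-[(2S,4R,6S)-6-{2-[3,4-bis(benzyloxy)phenyl]ethyl}-4-hydroxyoxan-2-yl]-2-methoxyphenyl acetate F3. Oxidation with Dess–Martin periodinane (NaHCO3, CH2Cl2) brings the route back at ketone 10.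

Step 6. Once the benzyl ethers are gone, scission of the cyclic secondary benzylic C–O bond may stall because the acetoxy group leaves the arene electron‑poor, and forcing conditions risk ring saturation. The fallback sets out from 11 and cleaves the bond by ionic hydrogenation.
- Methanolysis (K2CO3, MeOH, 0 °C) would give the free phenol (2S,4S,6S)-6-{2-[3,4-bis(benzyloxy)phenyl]ethyl}-2-(4-hydroxy-3-methoxyphenyl)oxan-4-ol F4.
- Et3SiH with BF3·OEt2 in CH2Cl2 at −40 to 0 °C should ionise the para‑hydroxy‑activated C1–O bond and deliver hydride to C1, giving (3R,5S)-7-[3,4-bis(benzyloxy)phenyl]-1-(4-hydroxy-3-methoxyphenyl)heptane-3,5-diol F5.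
- Neutral debenzylation (H2, Pd/C, EtOAc–MeOH) would give (3R,5S)-7-(3,4-dihydroxyphenyl)-1-(4-hydroxy-3-methoxyphenyl)heptane-3,5-diol F6.
- Peracetylation (Ac2O, pyridine, DMAP) returns to the route at pentaacetate 14.

Step 3. Facial discrimination may be insufficient with an unbranched aliphatic aldehyde, which would lower the enantiomeric purity of C5 and so of both target centres. The fallback sets out from 4 and builds the carbinol by epoxide resolution and opening. Corey–Chaykovsky methylenation (Me3S+ I−, NaH, DMSO–THF) would give racemic 2-{2-[3,4-bis(benzyloxy)phenyl]ethyl}oxirane F7. Hydrolytic kinetic resolution with (S,S)-(salen)Co(OAc) (trivalent cobalt; salen = N,N'-bis(3,5-di-tert-butylsalicylidene)-1,2-cyclohexanediamine; 0.55 equiv H2O) should leave (S)-2-{2-[3,4-bis(benzyloxy)phenyl]ethyl}oxirane F8. Opening at the terminal carbon with LiC≡CH·H2NCH2CH2NH2 in DMSO returns to the route at alcohol 7.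

**Further compounds**
F1 | step 4 | (S)-1-[3,4-bis(benzyloxy)phenyl]hex-5-en-3-ol | C=CC[C@@H](O)CCc1ccc(OCc2ccccc2)c(OCc2ccccc2)c1
F2 | step 4 | 4-[(2S,4R,6S)-6-{2-[3,4-bis(benzyloxy)phenyl]ethyl}-4-(trifluoroacetoxy)oxan-2-yl]-2-methoxyphenyl acetate | COc1cc([C@@H]2C[C@H](OC(=O)C(F)(F)F)C[C@H](CCc3ccc(OCc4ccccc4)c(OCc4ccccc4)c3)O2)ccc1OC(C)=O
F3 | step 4 | 4-[(2S,4R,6S)-6-{2-[3,4-bis(benzyloxy)phenyl]ethyl}-4-hydroxyoxan-2-yl]-2-methoxyphenyl acetate | COc1cc([C@@H]2C[C@H](O)C[C@H](CCc3ccc(OCc4ccccc4)c(OCc4ccccc4)c3)O2)ccc1OC(C)=O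
F4 | step 6 | (2S,4S,6S)-6-{2-[3,4-bis(benzyloxy)phenyl]ethyl}-2-(4-hydroxy-3-methoxyphenyl)oxan-4-ol | COc1cc([C@@H]2C[C@@H](O)C[C@H](CCc3ccc(OCc4ccccc4)c(OCc4ccccc4)c3)O2)ccc1O
F5 | step 6 | (3R,5S)-7-[3,4-bis(benzyloxy)phenyl]-1-(4-hydroxy-3-methoxyphenyl)heptane-3,5-diol | COc1cc(CC[C@H](C[C@H](CCc2ccc(OCc3ccccc3)c(OCc3ccccc3)c2)O)O)ccc1O
F6 | step 6 | (3R,5S)-7-(3,4-dihydroxyphenyl)-1-(4-hydroxy-3-methoxyphenyl)heptane-3,5-diol | COc1cc(CC[C@H](C[C@H](CCc2ccc(O)c(O)c2)O)O)ccc1O
F7 | step 3 | racemic 2-{2-[3,4-bis(benzyloxy)phenyl]ethyl}oxirane | C1OC1CCc1ccc(OCc2ccccc2)c(OCc2ccccc2)c1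
F8 | step 3 | (S)-2-{2-[3,4-bis(benzyloxy)phenyl]ethyl}oxirane | C1O[C@H]1CCc1ccc(OCc2ccccc2)c(OCc2ccccc2)c1
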